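- A small charge of substrate, 0.020 M, went into Sunday's flask at a steady rate over 20.0 h, and I wanted the share of target in what it became; the set-ups and earlier runs were these.

| flask | substrate | partner | remark | time |
|---|---|---|---|---|
| green | 0.020 M | 2 equiv | run made earlier |  |
| amber | 0.040 M | 2 equiv | run made earlier |  |
| Saturday's | 0.020 M | 2.00 equiv (fed, over 20.0 h) | a stirred flask in which partner is dosed at a steady rate over 20.0 h without added volume, worked up at 25 h | 25 h |
| Friday's | 0.020 M | 2.00 equiv | one stirred flow tank at steady state, fed with the mixture as stated, mean residence time 25 h |  |
| Sunday's | 0.020 M (fed, over 20.0 h) | 2.00 equiv | a stirred flask in which substrate is dosed at a steady rate over 20.0 h without added volume, worked up at 25 h | 25 h |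
| Wednesday's | 0.020 M | 2.00 equiv | everything together in a closed stirred flask, run for 25 h | 25 h |

| run | time / h | target / % | side product A / % | side product B / % |
|---|---|---|---|---|
| green | 4.00 | 17.5 | 8.9 | 1.3 |
| green | 8.00 | 27.1 | 17.3 | 2.4 |
| green | 10.0 | 30.1 | 18.7 | 3.1 |
| green | 15.0 | 34.8 | 24.0 | 3.1 |
| green | 20.0 | 38.0 | 29.3 | 5.5 |
| green | 25.0 | 39.6 | 32.2 | 8.9 |
| amber | 1.00 | 9.0 | 4.5 | 0 |
| amber | 2.00 | 18.5 | 3.5 | 1.2 |
| amber | 3.00 | 23.8 | 8.0 | 1.0 |
| amber | 4.00 | 29.6 | 9.2 | 2.0 |
| amber | 5.00 | 33.0 | 9.1 | 4.0 |
| amber | 6.00 | 34.3 | 12.7 | 2.6 |
| amber | 8.00 | 39.5 | 14.4 | 5.5 |

(readings scatter by 1 percentage point)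

* order of the set-ups by the share of target in all that became target or side product A or side product B, at the outlet or at the end, highest first (Saturday's / Friday's / Sunday's / Wednesday's)
* share of target in all that became target or side product A or side product B, at the outlet or at the end, Saturday's
* share of target in all that became target or side product A or side product B, at the outlet or at the end, Friday's
* share of target in all that became target or side product A or side product B, at the outlet or at the end, Sunday's
* share of target in all that became target or side product A or side product B, at the outlet or at the end, Wednesday's

- percentages count the substrate that a species holds: one side product B counts as two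
- the stated concentrations are those of everything mixed, before any reaction; amounts are the same in each set-up
- the feed brings no volume worth counting
- the earlier runs were made in a closed, stirred flask

- Substrate had two exits, with partner to target and by itself to side product A. So I took s, the target made per side product A made (the usual selectivity factor), as [partner]/K, and over a whole run s is the weighted mean partner divided by K.
- I counted half of side product B as target once made, reading it as target plus substrate, where the forecast leaned to two targets.
- Green's first reading gave s = 2.04; with partner taken at its charge, 0.0400 M, that reads K = 0.0196 M, the break-even partner, at which both exits run equally fast.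
- From above, for Sunday's: partner at its charge and no side product B give a share of 67.1%.
- From below, for Sunday's: green's s from 15.0 h to 25.0 h read 0.939, which reads as partner near 0.0184 M, less than the 0.0312 M that making target alone would leave. With green's proportion of side product B, 0.276, that estimate of the share is 38.6%.
- Tightened: Sunday's substrate came in over 20.0 h, so I chose green's s from 8.00 h onward, 1.06. That estimates Sunday's share at 51.4% without side product B and 41.9% with it.
- The forecast put Saturday's at 42%, Friday's at 48%, Wednesday's at 49% and Sunday's at 58%, from 53% to 62%, above my tightened top, with the order Sunday's > Wednesday's > Friday's > Saturday's: “Sunday's keeps partner high and target low”.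

    substrate + target → side product B (k = 1.80 × 10⁻⁴ L mol⁻¹ s⁻¹)
    2 partner → homo dimer (k = 1.30 × 10⁻⁴ L mol⁻¹ s⁻¹)
    partner → decomposed reagent (k = 4.80 × 10⁻⁶ s⁻¹)
    substrate → side product A (k = 7.60 × 10⁻⁶ s⁻¹)
    substrate + partner → target (k = 4.30 × 10⁻⁴ L mol⁻¹ s⁻¹)

- Sunday's gave 46.7%, inside the tightened bracket, Saturday's 39.5% and Wednesday's 50.2%, and the order was Wednesday's > Sunday's > Friday's > Saturday's. At the end Sunday's still held 45% of its substrate. Friday's tank stood at one partner level, 0.0184 M, and through K that level gives a share of 48.4% before side product B is counted; the tank gave 42.6%.

The earlier runs and the new flask were generated by integration with constants of no real substance; noise was put on by code.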